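**Strategy.** Ring A is disconnected at C8–C8a, C6–C7 and C4a–C8a. It is a 1,3,5-trioxygenated (phloroglucinol) ring in which O5, O7 and O8a need different fates and the C8 side chain is flanked by two of them. A Danheiser benzannulation of 3-ethoxycyclobutenone with a triisopropylsilyl ynol ether that already carries the (R)-configured, silyl-protected chain builds this ring in a single step. It delivers O8a as free phenol, O7 as silyl ether and O5 as ethyl ether, leaving C4a as the only open ortho carbon. The ynol ether comes from methacrolein in three steps. Ortho-formylation, alkynylation, oxidation and amine-induced closure then add ring C before dealkylation and desilylation.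

Key step: step 4

Remark 1: ring-A carbons of all intermediates are given their flavone locants (C4a, C5–C8, C8a).
Remark 2: the (R)-phosphoric acid of step 1 is assumed to direct the propargyl group to the Re face of the aldehyde, as it does in the related allylborations.
Remark 3: the carbinol epimers of 21 are carried on as a mixture, because that centre is oxidised in step 9.

**Step 1**
Reactants: 1 methacrolein; 2 allenylboronic acid pinacol ester
Product: 4 (3R)-2-methylhex-1-en-5-yn-3-ol, via pinacol borate 3 (not isolated)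
Conditions: (R)-3,3'-bis(2,4,6-triisopropylphenyl)-1,1'-binaphthyl-2,2'-diyl hydrogen phosphate (10 mol %), 4 Å MS, toluene, −20 °C; aq. NaHCO3, silica gel
Reagents that add atoms: none
Why: Chiral Brønsted acid-catalysed allenylboration (aldehyde propargylation) through a closed six-membered SE2′ transition state, in which the (R)-acid bridges a boronate oxygen and the formyl hydrogen and should expose the Re face of methacrolein, setting the carbinol centre as (R) and giving only the homopropargylic alcohol.

**Step 2**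
Reactants: 4 (3R)-2-methylhex-1-en-5-yn-3-ol
Product: 5 tert-butyldimethyl{[(3R)-2-methylhex-1-en-5-yn-3-yl]oxy}silane
Conditions: TBSCl, imidazole, DMF, 0 °C → rt
Reagents that add atoms: tert-butyldimethylsilyl chloride, CC(C)(C)[Si](C)(C)Cl
Why: Routine silyl ether formation on a secondary allylic alcohol, which does not touch the stereocentre.

**Step 3**
Reactants: 5 tert-butyldimethyl{[(3R)-2-methylhex-1-en-5-yn-3-yl]oxy}silane
Product: 8 (4R)-4-(tert-butyldimethylsilyloxy)-5-methyl-1-(triisopropylsilyloxy)hex-5-en-1-yne, via lithium acetylide 6 (not isolated), via lithium ynolate 7 (not isolated)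
Conditions: n-BuLi, THF, −78 °C; t-BuOOLi (from t-BuOOH and LiN(SiMe3)2), −78 → 0 °C; i-Pr3SiOTf, −78 → 0 °C; rapid filtration through Et3N-deactivated silica
Reagents that add atoms: tert-butyl hydroperoxide, CC(C)(C)OO; triisopropylsilyl trifluoromethanesulfonate, CC(C)[Si](C(C)C)(C(C)C)OS(=O)(=O)C(F)(F)F
Why: Electrophilic oxygenation of the lithium acetylide by lithium tert-butyl peroxide gives the ynolate, and O-silylation by the hard, bulky silyl triflate gives the ynol silyl ether (ynolate formation and O-silylation), the silyloxy group lying gamma to the carbanionic carbon so that it cannot be eliminated and the stereocentre stays intact.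

**Step 4**
Reactants: 8 (4R)-4-(tert-butyldimethylsilyloxy)-5-methyl-1-(triisopropylsilyloxy)hex-5-en-1-yne; 9 3-ethoxycyclobut-2-en-1-one
Product: 14 2-[(2R)-2-(tert-butyldimethylsilyloxy)-3-methylbut-3-en-1-yl]-5-ethoxy-3-(triisopropylsilyloxy)phenol, via vinylketene 10 (not isolated), via vinylcyclobutenone 11 (not isolated), via dienylketene 12 (not isolated), via cyclohexadienone 13 (not isolated)
Conditions: 9 (1.5 equiv), toluene, 80 °C then 110 °C, sealed tube, argon
Reagents that add atoms: none
Why: Heating should open 9 by four-electron electrocyclic cleavage to vinylketene 10, which adds [2+2] across the electron-rich triple bond of 8 to give 11; a second four-electron opening gives dienylketene 12, six-electron electrocyclisation gives dienone 13, and tautomerisation gives phenol 14. The closest precedent is the Danheiser benzannulation of cyclobutenones with siloxyalkynes, the 3-alkoxy group on the cyclobutenone being the less common element. Ring A, the only ring kept, closes by thermal disrotatory 6π electrocyclisation (C4a–C8a) after C8–C8a and C6–C7 have been made in the [2+2] step, the four-membered ring of 11 being transient. No stereocentre is created, and the existing (R)-carbinol, one CH2 group away from the alkyne, is not involved. The selectivity needed is regiochemical: the polarised ynol ether makes its chain-bearing carbon the nucleophile toward the ketene carbonyl carbon, so the chain should end up between the free hydroxyl (C8a) and the silyloxy group (C7), with the ethoxy group para to it (C5).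

**Step 5**
Reactants: 14 2-[(2R)-2-(tert-butyldimethylsilyloxy)-3-methylbut-3-en-1-yl]-5-ethoxy-3-(triisopropylsilyloxy)phenol
Product: 16 3-[(2R)-2-(tert-butyldimethylsilyloxy)-3-methylbut-3-en-1-yl]-6-ethoxy-2-hydroxy-4-(triisopropylsilyloxy)benzaldehyde, via hydroxymethylphenol 15 (not isolated)
Conditions: MgCl2, Et3N, (CH2O)n, MeCN, 80 °C; aq. NH4Cl
Reagents that add atoms: formaldehyde (as paraformaldehyde), C=O
Why: Magnesium-mediated ortho-formylation (Casnati–Skattebøl), in which the magnesium phenoxide delivers formaldehyde to the ortho carbon and a second formaldehyde oxidises the benzylic alkoxide of 15 by hydride transfer, so that only C4a, the single free ortho position, should react and the para carbon C6 is left alone.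

**Step 6**
Reactants: 17 4-hydroxybenzaldehyde
Product: 18 4-(triisopropylsilyloxy)benzaldehyde
Conditions: i-Pr3SiCl, imidazole, DMF, rt
Reagents that add atoms: triisopropylsilyl chloride, CC(C)[Si](Cl)(C(C)C)C(C)C
Why: Routine phenol silylation, giving a hindered aryl silyl ether that matches the one on O7.

**Step 7**
Reactants: 18 4-(triisopropylsilyloxy)benzaldehyde
Product: 19 (4-ethynylphenoxy)triisopropylsilane
Conditions: MeC(O)C(N2)P(O)(OMe)2, K2CO3, MeOH, 0 °C → rt
Reagents that add atoms: dimethyl (1-diazo-2-oxopropyl)phosphonate (Ohira–Bestmann reagent), CC(=O)C(=[N+]=[N-])P(=O)(OC)OC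
Why: Seyferth–Gilbert homologation with the Ohira–Bestmann reagent converts the aldehyde into the terminal alkyne under mild carbonate conditions that the hindered aryl silyl ether should survive.

**Step 8**
Reactants: 16 3-[(2R)-2-(tert-butyldimethylsilyloxy)-3-methylbut-3-en-1-yl]-6-ethoxy-2-hydroxy-4-(triisopropylsilyloxy)benzaldehyde; 19 (4-ethynylphenoxy)triisopropylsilane
Product: 21 2-[(2R)-2-(tert-butyldimethylsilyloxy)-3-methylbut-3-en-1-yl]-5-ethoxy-6-{1-hydroxy-3-[4-(triisopropylsilyloxy)phenyl]prop-2-yn-1-yl}-3-(triisopropylsilyloxy)phenol, via lithium arylacetylide 20 (not isolated)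
Conditions: 19 (3 equiv), n-BuLi (2.9 equiv), THF, −78 °C; then 16, −78 → 0 °C; aq. NH4Cl; crude product used directly
Reagents that add atoms: none
Why: 1,2-Addition of a lithium acetylide to an aldehyde, in which the first equivalent only deprotonates the phenol and the excess adds to the formyl group, the new carbinol centre being formed without control and removed in step 9.

**Step 9**
Reactants: 21 2-[(2R)-2-(tert-butyldimethylsilyloxy)-3-methylbut-3-en-1-yl]-5-ethoxy-6-{1-hydroxy-3-[4-(triisopropylsilyloxy)phenyl]prop-2-yn-1-yl}-3-(triisopropylsilyloxy)phenol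
Product: 22 1-{3-[(2R)-2-(tert-butyldimethylsilyloxy)-3-methylbut-3-en-1-yl]-6-ethoxy-2-hydroxy-4-(triisopropylsilyloxy)phenyl}-3-[4-(triisopropylsilyloxy)phenyl]prop-2-yn-1-one
Conditions: MnO2 (activated, excess), CH2Cl2, rt
Reagents that add atoms: none
Why: MnO2 oxidation of a benzylic and propargylic alcohol to the ynone, a reagent that should leave silyl ethers, the isolated alkene and the hydrogen-bonded phenol untouched.

**Step 10**
Reactants: 22 1-{3-[(2R)-2-(tert-butyldimethylsilyloxy)-3-methylbut-3-en-1-yl]-6-ethoxy-2-hydroxy-4-(triisopropylsilyloxy)phenyl}-3-[4-(triisopropylsilyloxy)phenyl]prop-2-yn-1-one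
Product: 24 8-[(2R)-2-(tert-butyldimethylsilyloxy)-3-methylbut-3-en-1-yl]-5-ethoxy-7-(triisopropylsilyloxy)-2-[4-(triisopropylsilyloxy)phenyl]-4H-chromen-4-one, via enaminone 23 (not isolated)
Conditions: Et2NH, EtOH, rt → 50 °C
Reagents that add atoms: none
Why: Amine-mediated cycloisomerisation of an ortho-hydroxyaryl ynone, in which conjugate addition of Et2NH gives enaminone 23 and addition–elimination by the only free phenol (O8a) at the beta carbon closes the pyranone in the 6-endo sense, avoiding the 5-exo (aurone) mode and fixing the chain at C8.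

**Step 11**
Reactants: 24 8-[(2R)-2-(tert-butyldimethylsilyloxy)-3-methylbut-3-en-1-yl]-5-ethoxy-7-(triisopropylsilyloxy)-2-[4-(triisopropylsilyloxy)phenyl]-4H-chromen-4-one
Product: 26 8-[(2R)-2-(tert-butyldimethylsilyloxy)-3-methylbut-3-en-1-yl]-5-hydroxy-7-(triisopropylsilyloxy)-2-[4-(triisopropylsilyloxy)phenyl]-4H-chromen-4-one, via dichloroboron chelate 25 (not isolated)
Conditions: BCl3, n-Bu4NI, CH2Cl2, −78 → 0 °C; cold aq. NaHCO3 quench
Reagents that add atoms: none
Why: Chelation-assisted aryl ether cleavage, in which BCl3 is held between the C4 carbonyl and O5 and iodide removes the ethyl group by SN2 to leave chelate 25, so that only the peri ether should be cleaved and, with no protic acid present before the basic quench, the hindered silyl ethers and the alkene should survive.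

**Step 12**
Reactants: 26 8-[(2R)-2-(tert-butyldimethylsilyloxy)-3-methylbut-3-en-1-yl]-5-hydroxy-7-(triisopropylsilyloxy)-2-[4-(triisopropylsilyloxy)phenyl]-4H-chromen-4-one
Product: 27 5,7-dihydroxy-8-[(2R)-2-hydroxy-3-methylbut-3-en-1-yl]-2-(4-hydroxyphenyl)-4H-chromen-4-one
Conditions: n-Bu4NF, AcOH, THF, 0 → 40 °C
Reagents that add atoms: none
Why: Fluoride-driven desilylation removes both aryl triisopropylsilyl groups and the secondary tert-butyldimethylsilyl ether under buffered, non-acidic conditions that can neither ionise the allylic alcohol nor cyclise the chain onto O7.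

**Compound list**
1 | methacrolein | C=C(C)C=O | starting material
2 | allenylboronic acid pinacol ester | C=C=CB1OC(C)(C)C(C)(C)O1 | starting material
3 | 4,4,5,5-tetramethyl-2-{[(3R)-2-methylhex-1-en-5-yn-3-yl]oxy}-1,3,2-dioxaborolane | C=C(C)[C@H](OB1OC(C)(C)C(C)(C)O1)CC#C | intermediate
4 | (3R)-2-methylhex-1-en-5-yn-3-ol | C=C(C)[C@H](O)CC#C | intermediate
5 | tert-butyldimethyl{[(3R)-2-methylhex-1-en-5-yn-3-yl]oxy}silane | C=C(C)[C@H](O[Si](C)(C)C(C)(C)C)CC#C | intermediate
6 | lithium acetylide of 5 | C=C(C)[C@H](O[Si](C)(C)C(C)(C)C)CC#C[Li] | intermediate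
7 | lithium (4R)-4-(tert-butyldimethylsilyloxy)-5-methylhex-5-en-1-yn-1-olate | C=C(C)[C@H](O[Si](C)(C)C(C)(C)C)CC#CO[Li] | intermediate
8 | (4R)-4-(tert-butyldimethylsilyloxy)-5-methyl-1-(triisopropylsilyloxy)hex-5-en-1-yne | C=C(C)[C@H](O[Si](C)(C)C(C)(C)C)CC#CO[Si](C(C)C)(C(C)C)C(C)C | intermediate
9 | 3-ethoxycyclobut-2-en-1-one | CCOC1=CC(=O)C1 | starting material
10 | 3-ethoxybuta-1,3-dien-1-one (vinylketene) | C=C(OCC)C=C=O | intermediate
11 | 2-[(2R)-2-(tert-butyldimethylsilyloxy)-3-methylbut-3-en-1-yl]-4-(1-ethoxyvinyl)-3-(triisopropylsilyloxy)cyclobut-2-en-1-one | C=C(C)[C@H](O[Si](C)(C)C(C)(C)C)CC1=C(O[Si](C(C)C)(C(C)C)C(C)C)C(C(=C)OCC)C1=O | intermediate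
12 | dienylketene from ring opening of 11 (ketene carbon and ethoxyvinyl group cis on the central double bond) | C=C(C)[C@H](O[Si](C)(C)C(C)(C)C)CC(=C=O)/C(O[Si](C(C)C)(C(C)C)C(C)C)=C\C(=C)OCC | intermediate
13 | 2-[(2R)-2-(tert-butyldimethylsilyloxy)-3-methylbut-3-en-1-yl]-5-ethoxy-3-(triisopropylsilyloxy)cyclohexa-2,4-dien-1-one | C=C(C)[C@H](O[Si](C)(C)C(C)(C)C)CC1=C(O[Si](C(C)C)(C(C)C)C(C)C)C=C(OCC)CC1=O | intermediate
14 | 2-[(2R)-2-(tert-butyldimethylsilyloxy)-3-methylbut-3-en-1-yl]-5-ethoxy-3-(triisopropylsilyloxy)phenol | C=C(C)[C@H](O[Si](C)(C)C(C)(C)C)Cc1c(O)cc(OCC)cc1O[Si](C(C)C)(C(C)C)C(C)C | intermediate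
15 | 2-[(2R)-2-(tert-butyldimethylsilyloxy)-3-methylbut-3-en-1-yl]-5-ethoxy-6-(hydroxymethyl)-3-(triisopropylsilyloxy)phenol (present as its magnesium alkoxide) | C=C(C)[C@H](O[Si](C)(C)C(C)(C)C)Cc1c(O)c(CO)c(OCC)cc1O[Si](C(C)C)(C(C)C)C(C)C | intermediate
16 | 3-[(2R)-2-(tert-butyldimethylsilyloxy)-3-methylbut-3-en-1-yl]-6-ethoxy-2-hydroxy-4-(triisopropylsilyloxy)benzaldehyde | C=C(C)[C@H](O[Si](C)(C)C(C)(C)C)Cc1c(O)c(C=O)c(OCC)cc1O[Si](C(C)C)(C(C)C)C(C)C | intermediate
17 | 4-hydroxybenzaldehyde | O=Cc1ccc(O)cc1 | starting material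
18 | 4-(triisopropylsilyloxy)benzaldehyde | O=Cc1ccc(O[Si](C(C)C)(C(C)C)C(C)C)cc1 | intermediate
19 | (4-ethynylphenoxy)triisopropylsilane | C#Cc1ccc(O[Si](C(C)C)(C(C)C)C(C)C)cc1 | intermediate
20 | lithium acetylide of 19 | [Li]C#Cc1ccc(O[Si](C(C)C)(C(C)C)C(C)C)cc1 | intermediate
21 | 2-[(2R)-2-(tert-butyldimethylsilyloxy)-3-methylbut-3-en-1-yl]-5-ethoxy-6-{1-hydroxy-3-[4-(triisopropylsilyloxy)phenyl]prop-2-yn-1-yl}-3-(triisopropylsilyloxy)phenol (both epimers at the new carbinol carbon) | C=C(C)[C@H](O[Si](C)(C)C(C)(C)C)Cc1c(O)c(C(O)C#Cc2ccc(O[Si](C(C)C)(C(C)C)C(C)C)cc2)c(OCC)cc1O[Si](C(C)C)(C(C)C)C(C)C | intermediate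
22 | 1-{3-[(2R)-2-(tert-butyldimethylsilyloxy)-3-methylbut-3-en-1-yl]-6-ethoxy-2-hydroxy-4-(triisopropylsilyloxy)phenyl}-3-[4-(triisopropylsilyloxy)phenyl]prop-2-yn-1-one | C=C(C)[C@H](O[Si](C)(C)C(C)(C)C)Cc1c(O)c(C(=O)C#Cc2ccc(O[Si](C(C)C)(C(C)C)C(C)C)cc2)c(OCC)cc1O[Si](C(C)C)(C(C)C)C(C)C | intermediate
23 | 3-(diethylamino)enone from 22 and diethylamine (alkene geometry not fixed) | C=C(C)[C@H](O[Si](C)(C)C(C)(C)C)Cc1c(O)c(C(=O)C=C(N(CC)CC)c2ccc(O[Si](C(C)C)(C(C)C)C(C)C)cc2)c(OCC)cc1O[Si](C(C)C)(C(C)C)C(C)C | intermediate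
24 | 8-[(2R)-2-(tert-butyldimethylsilyloxy)-3-methylbut-3-en-1-yl]-5-ethoxy-7-(triisopropylsilyloxy)-2-[4-(triisopropylsilyloxy)phenyl]-4H-chromen-4-one | C=C(C)[C@H](O[Si](C)(C)C(C)(C)C)Cc1c(O[Si](C(C)C)(C(C)C)C(C)C)cc(OCC)c2c(=O)cc(-c3ccc(O[Si](C(C)C)(C(C)C)C(C)C)cc3)oc12 | intermediate
25 | 5-O-dichloroboryl chelate of 26 | C=C(C)[C@H](O[Si](C)(C)C(C)(C)C)Cc1c(O[Si](C(C)C)(C(C)C)C(C)C)cc(OB(Cl)Cl)c2c(=O)cc(-c3ccc(O[Si](C(C)C)(C(C)C)C(C)C)cc3)oc12 | intermediate
26 | 8-[(2R)-2-(tert-butyldimethylsilyloxy)-3-methylbut-3-en-1-yl]-5-hydroxy-7-(triisopropylsilyloxy)-2-[4-(triisopropylsilyloxy)phenyl]-4H-chromen-4-one | C=C(C)[C@H](O[Si](C)(C)C(C)(C)C)Cc1c(O[Si](C(C)C)(C(C)C)C(C)C)cc(O)c2c(=O)cc(-c3ccc(O[Si](C(C)C)(C(C)C)C(C)C)cc3)oc12 | intermediate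
27 | 5,7-dihydroxy-8-[(2R)-2-hydroxy-3-methylbut-3-en-1-yl]-2-(4-hydroxyphenyl)-4H-chromen-4-one | C=C(C)[C@H](O)Cc1c(O)cc(O)c2c(=O)cc(-c3ccc(O)cc3)oc12 | target

**Step count**
Total: 12 steps. Longest linear sequence: 10 steps (steps 1–5 and 8–12).

**Steps most likely to fail**

Step 4. The donor-substituted cyclobutenone may open too slowly, so that at the temperature required the ynol ether undergoes oxygen-to-carbon silyl shift, or the vinylketene is lost to self-condensation and to acylation of the phenol product. The fallback sets out from 8 and returns at 14. It generates the same vinylketene 10 at room temperature by photochemical Wolff rearrangement instead of thermal ring opening. Ethyl vinyl ether is lithiated (t-BuLi, THF, −78 → 0 °C) to 1-ethoxyvinyllithium F1, which is acylated with N-methoxy-N-methylacetamide to 3-ethoxybut-3-en-2-one F2. Trifluoroacetylation of its lithium enolate (LiN(SiMe3)2, CF3CO2CH2CF3, −78 °C) gives 5-ethoxy-1,1,1-trifluorohex-5-ene-2,4-dione F3, and diazo transfer with loss of the trifluoroacetyl group (MsN3, Et3N, MeCN, water) gives 1-diazo-3-ethoxybut-3-en-2-one F4. Irradiation of F4 with 8 (CH2Cl2, 300 nm, rt) and brief warming to 80 °C should then lead through 10–13 to 14.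

Step 11. The Lewis acid may ionise the allylic silyl ether or add hydrogen halide to the isopropenyl group before the ethyl group is lost, or the ethyl ether may be cleaved incompletely at the low temperature those groups require. The fallback sets out from 24 and returns at 27. It reverses the order of the last two operations and replaces the Lewis acid by an anionic dealkylation. Desilylation of 24 (n-Bu4NF, AcOH, THF) gives 5-ethoxy-7-hydroxy-8-[(2R)-2-hydroxy-3-methylbut-3-en-1-yl]-2-(4-hydroxyphenyl)-4H-chromen-4-one F5. Heating F5 with excess NaSEt in DMF (110–130 °C, argon) should remove the ethyl group by thiolate SN2 attack, the phenoxide form of the flavone resisting ring opening, and acidification gives 27.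

Step 1. Facial discrimination may be poor with a small, alpha-branched enal, or the uncatalysed racemic addition may compete, giving material of insufficient enantiomeric purity. The fallback sets out from 1 and returns at 4. It replaces asymmetric induction by resolution. Barbier propargylation of 1 (Zn dust, propargyl bromide, THF/aq. NH4Cl) gives rac-2-methylhex-1-en-5-yn-3-ol F6. Sharpless kinetic resolution (Ti(OiPr)4, L-(+)-diisopropyl tartrate, t-BuOOH 0.6 equiv, 4 Å MS, CH2Cl2, −20 °C) should epoxidise the (S)-enantiomer to (1S)-1-[(2R)-2-methyloxiran-2-yl]but-3-yn-1-ol F7, which is separated by chromatography, and leave (R)-alcohol 4, at most half of the material.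

**Further compounds**
F1 | step 4 | 1-ethoxyvinyllithium | [Li]C(=C)OCC
F2 | step 4 | 3-ethoxybut-3-en-2-one | C=C(OCC)C(C)=O
F3 | step 4 | 5-ethoxy-1,1,1-trifluorohex-5-ene-2,4-dione | C=C(OCC)C(=O)CC(=O)C(F)(F)F
F4 | step 4 | 1-diazo-3-ethoxybut-3-en-2-one | C=C(OCC)C(=O)C=[N+]=[N-]
F5 | step 11 | 5-ethoxy-7-hydroxy-8-[(2R)-2-hydroxy-3-methylbut-3-en-1-yl]-2-(4-hydroxyphenyl)-4H-chromen-4-one | C=C(C)[C@H](O)Cc1c(O)cc(OCC)c2c(=O)cc(-c3ccc(O)cc3)oc12
F6 | step 1 | rac-2-methylhex-1-en-5-yn-3-ol | C=C(C)C(O)CC#C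
F7 | step 1 | (1S)-1-[(2R)-2-methyloxiran-2-yl]but-3-yn-1-ol | C[C@@]1(CO1)[C@@H](O)CC#C
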